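**Retrosynthetic overview**

1. The last C–C operations are cosmetic: target 27 comes from diimide saturation of the side-chain alkene of dienone 26, and 26 from dehydration of β-peroxy alcohol 24, whose carbinol is the relic of an epoxide.
2. The 1,2-dioxane (second and last ring) gets both C–O bonds from H2O2 by stereospecific substitutions: the tertiary C6–O bond by invertive opening of a Shi epoxide, the secondary C3–O bond by invertive 6-exo displacement of a mesylate.
3. Propanoate C2 and dioxane C3 come from a Brown (Z)-crotylation (vinyl = masked ester); the (E)-trisubstituted alkene for the epoxidation and the C4–C5 bond come from a Claisen rearrangement.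
4. The cyclohexenone (first ring) is cut at C1–C2 and C3–C4 into pent-3-ynyl pivalate (the C2=C3 pair with its methyl group and side chain) and 2,2-dimethylcyclopropanecarbonyl chloride (C1, C6, C5, C4).
5. Enabling feature: in the 2,4,4-trimethylcyclohex-2-enone ring the carbonyl carbon C1 and the gem-dimethyl quaternary carbon C4 flank the tetrasubstituted C2=C3 bond and are tied together by C5–C6, so C1 can arrive as an acyl chloride and C4 as a tertiary cation set free by C–C cleavage of a cyclopropane.

Key step: step 3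

Remark: racemic 1 is used because its only stereocentre becomes a CH2 group in step 3. Locants in the text are those of the target (cyclohexenone C1 = carbonyl carbon; dioxane C3 and C6; propanoate C2).

**Route**

Step 1
Reactants: 1 2,2-dimethylcyclopropane-1-carboxylic acid (racemic)
Product: 2 2,2-dimethylcyclopropane-1-carbonyl chloride (racemic)
Conditions: (COCl)2, DMF (cat.), CH2Cl2, 0 °C → rt
Reagents that add atoms: oxalyl chloride, ClC(=O)C(=O)Cl
Why: Standard acid chloride formation through the chloroiminium salt; the conditions are non-ionising, so the cyclopropane should stay closed.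

Step 2
Reactants: 3 pent-3-yn-1-ol
Product: 4 pent-3-yn-1-yl pivalate
Conditions: PivCl, pyridine, DMAP (cat.), CH2Cl2, 0 °C → rt
Reagents that add atoms: pivaloyl chloride, CC(C)(C)C(=O)Cl
Why: Simple O-acylation; the hindered ester is chosen because it should survive brief exposure to Cp2Zr(H)Cl and the AlCl3 of step 3.

Step 3
Reactants: 4 pent-3-yn-1-yl pivalate; 2 2,2-dimethylcyclopropane-1-carbonyl chloride
Product: 8 2-(2,6,6-trimethyl-3-oxocyclohex-1-en-1-yl)ethyl pivalate, via alkenylzirconocene chloride 5 (not isolated), via alkenylaluminium dichloride 6 (not isolated), via cyclopropyl enone 7 (not isolated)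
Conditions: Cp2Zr(H)Cl (1.3 equiv), CH2Cl2, rt; AlCl3 (3 equiv), 0 °C; 2, −30 °C → rt; aq. Rochelle salt
Reagents that add atoms: none
Why: Proposed new method: syn-hydrozirconation of 4 should place zirconium on the methyl-bearing alkyne carbon (the less hindered end, reinforced by equilibration with the slight excess of Cp2Zr(H)Cl), Zr-to-Al exchange and acylation of 6 by 2 then join the future carbonyl carbon to the methyl-bearing alkene carbon with retention of geometry, and the AlCl3-bound cyclopropyl enone 7 ionises at the cyclopropane bond to the gem-dimethyl carbon to a tertiary cation/aluminium dienolate that attacks the side-chain-bearing alkene carbon before proton loss gives the conjugated enone. The closest known reaction types are the acylation of alkenylalanes made by Zr/Al exchange and the acid-promoted homo-Nazarov cyclisation of alkenyl cyclopropyl ketones, merged here and extended to a donor that is only a gem-dialkyl group. The six-membered ring closes by a 6-endo cation–olefin attack on the β-carbon of the enone, a formal [4+2] union of a C1/C4 dielectrophile with the two alkyne carbons. No stereocentre is created, and the single stereocentre of 2 becomes the C6 methylene. Regiocontrol is needed in three places: hydrozirconation (methyl versus the larger CH2CH2OPiv arm), the cyclopropane bond that breaks (only cleavage toward the gem-dimethyl carbon gives a tertiary cation), and ring size (β-attack gives an oxyallyl cation, α-attack would leave an unstabilised secondary cation). Chloride capture, elimination, dihydrofuran formation and re-closure to the cyclopropane all return to the same cation, so the irreversible C–C bond formation should drain them.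

Step 4
Reactants: 8 2-(2,6,6-trimethyl-3-oxocyclohex-1-en-1-yl)ethyl pivalate
Product: 9 3-(2-hydroxyethyl)-2,4,4-trimethylcyclohex-2-en-1-one
Conditions: K2CO3, MeOH, 40 °C
Reagents that add atoms: none
Why: Base-catalysed methanolysis of the ester; the enone has no epimerisable centre and its fully substituted β-carbon should resist methoxide addition.

Step 5
Reactants: 9 3-(2-hydroxyethyl)-2,4,4-trimethylcyclohex-2-en-1-one
Product: 10 (2,6,6-trimethyl-3-oxocyclohex-1-en-1-yl)acetaldehyde
Conditions: Dess–Martin periodinane, NaHCO3, CH2Cl2, 0 °C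
Reagents that add atoms: none
Why: Dess–Martin oxidation under buffered, non-basic conditions, which should keep the doubly activated CH2 group from enolising; 10 is used crude.

Step 6
Reactants: 10 (2,6,6-trimethyl-3-oxocyclohex-1-en-1-yl)acetaldehyde
Product: 12 3-(2-hydroxy-3-methylbut-3-en-1-yl)-2,4,4-trimethylcyclohex-2-en-1-one (racemic), via chromium alkoxide 11 (not isolated)
Conditions: 2-bromopropene, CrCl2 (4 equiv), NiCl2 (2 mol%), DMF, rt; aq. work-up
Reagents that add atoms: 2-bromopropene, CC(Br)=C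
Why: Nozaki–Hiyama–Kishi addition: the non-basic alkenylchromium reagent should add to the aldehyde and leave the enone ketone and the acidic CH2 alone; the new carbinol centre is racemic and is erased in step 7.

Step 7
Reactants: 12 3-(2-hydroxy-3-methylbut-3-en-1-yl)-2,4,4-trimethylcyclohex-2-en-1-one
Product: 14 (4E)-4-methyl-6-(2,6,6-trimethyl-3-oxocyclohex-1-en-1-yl)hex-4-enal, via allyl vinyl ether 13 (not isolated)
Conditions: ethyl vinyl ether (solvent), Hg(OAc)2 (10 mol%), reflux; then toluene, 130 °C, sealed tube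
Reagents that add atoms: ethyl vinyl ether, CCOC=C
Why: Vinyl ether exchange followed by Claisen rearrangement; the chair transition state with the CH2–enone arm equatorial should give the (E)-trisubstituted alkene and delivers the aldehyde directly, so no hydride reagent meets the enone.

Step 8
Reactants: 14 (4E)-4-methyl-6-(2,6,6-trimethyl-3-oxocyclohex-1-en-1-yl)hex-4-enal
Product: 16 3-[(2E,6S,7S)-6-hydroxy-3,7-dimethylnona-2,8-dien-1-yl]-2,4,4-trimethylcyclohex-2-en-1-one, via borinate ester 15 (not isolated)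
Conditions: cis-but-2-ene, KOt-Bu, n-BuLi, THF, −78 → −45 °C; (+)-Ipc2BOMe [from (−)-α-pinene], −78 °C; BF3·OEt2; 14, −78 °C; ethanolamine work-up
Reagents that add atoms: cis-but-2-ene, C/C=C\C
Why: Brown crotylation through a closed chair transition state: the (Z)-crotyl geometry gives the syn relationship and the isopinocampheyl groups from (−)-α-pinene direct attack to the Re face, which should set the carbinol (6S) and the methyl-bearing centre (7S, the future propanoate C2); the aldehyde reacts at −78 °C while the ketone does not, and the non-oxidative work-up spares the enone.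

Step 9
Reactants: 16 3-[(2E,6S,7S)-6-hydroxy-3,7-dimethylnona-2,8-dien-1-yl]-2,4,4-trimethylcyclohex-2-en-1-one
Product: 17 (3S,4S,7E)-3,7-dimethyl-9-(2,6,6-trimethyl-3-oxocyclohex-1-en-1-yl)nona-1,7-dien-4-yl methanesulfonate
Conditions: MsCl, Et3N, CH2Cl2, 0 °C
Reagents that add atoms: methanesulfonyl chloride, CS(=O)(=O)Cl
Why: O-sulfonylation with retention (the C–O bond is not touched); it is done before the epoxidation so that no free hydroxyl can later open the epoxide to a tetrahydrofuran.

Step 10
Reactants: 17 (3S,4S,7E)-3,7-dimethyl-9-(2,6,6-trimethyl-3-oxocyclohex-1-en-1-yl)nona-1,7-dien-4-yl methanesulfonate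
Product: 18 (3S,4S)-3-methyl-6-{(2R,3R)-2-methyl-3-[(2,6,6-trimethyl-3-oxocyclohex-1-en-1-yl)methyl]oxiran-2-yl}hex-1-en-4-yl methanesulfonate
Conditions: D-fructose-derived ketone catalyst (30 mol%), Oxone (2KHSO5·KHSO4·K2SO4), K2CO3, Bu4NHSO4, Na2B4O7 buffer, MeCN/dimethoxymethane/H2O, 0 °C
Reagents that add atoms: potassium peroxymonosulfate, [K+].[O-]S(=O)(=O)OO
Why: Shi epoxidation: the chiral dioxirane is electrophilic and should pick the electron-rich (E)-trisubstituted alkene over the terminal vinyl group and the enone, and the D-fructose-derived catalyst with its spiro transition state should give the (2R,3R)-oxirane.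

Step 11
Reactants: 18 (3S,4S)-3-methyl-6-{(2R,3R)-2-methyl-3-[(2,6,6-trimethyl-3-oxocyclohex-1-en-1-yl)methyl]oxiran-2-yl}hex-1-en-4-yl methanesulfonate
Product: 19 (3S,4S,7S,8R)-7-hydroperoxy-8-hydroxy-3,7-dimethyl-9-(2,6,6-trimethyl-3-oxocyclohex-1-en-1-yl)non-1-en-4-yl methanesulfonate
Conditions: H2O2 (anhydrous, in Et2O, excess), H3PMo12O40 (2 mol%), Et2O, 0 °C → rt
Reagents that add atoms: hydrogen peroxide, OO
Why: Acid-catalysed perhydrolysis of a trisubstituted epoxide: H2O2 should attack the tertiary carbon in a borderline SN2 opening with inversion, which sets the peroxide-bearing quaternary centre (the future dioxane C6) from the epoxide configuration; the mesylate, vinyl group and enone are inert to these conditions.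

Step 12
Reactants: 19 (3S,4S,7S,8R)-7-hydroperoxy-8-hydroxy-3,7-dimethyl-9-(2,6,6-trimethyl-3-oxocyclohex-1-en-1-yl)non-1-en-4-yl methanesulfonate
Product: 20 3-{(2R)-2-[(3S,6R)-6-[(2S)-but-3-en-2-yl]-3-methyl-1,2-dioxan-3-yl]-2-hydroxyethyl}-2,4,4-trimethylcyclohex-2-en-1-one
Conditions: KOt-Bu (1.05 equiv), 18-crown-6 (0.2 equiv), THF, 0 °C
Reagents that add atoms: none
Why: Intramolecular alkylation of a hydroperoxide: one equivalent of base ionises only the OOH group, and the weakly basic, strongly nucleophilic peroxide anion should displace the secondary mesylate 6-exo-tet with inversion, which closes the 1,2-dioxane and sets its C3 as (R).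

Step 13
Reactants: 20 3-{(2R)-2-[(3S,6R)-6-[(2S)-but-3-en-2-yl]-3-methyl-1,2-dioxan-3-yl]-2-hydroxyethyl}-2,4,4-trimethylcyclohex-2-en-1-one
Product: 22 (2R)-2-{(3R,6S)-6-[(1R)-1-hydroxy-2-(2,6,6-trimethyl-3-oxocyclohex-1-en-1-yl)ethyl]-6-methyl-1,2-dioxan-3-yl}propanal, via diol 21 (not isolated)
Conditions: OsO4 (2 mol%), NaIO4 (4 equiv), 2,6-lutidine, dioxane/H2O, rt
Reagents that add atoms: osmium tetroxide (catalytic oxygen carrier), O=[Os](=O)(=O)=O; sodium periodate, [Na+].[O-]I(=O)(=O)=O
Why: Lemieux–Johnson cleavage: OsO4 should dihydroxylate only the monosubstituted vinyl group (the tetrasubstituted, electron-poor enone alkene is inert) and periodate cleaves the diol; the dialkyl peroxide tolerates both oxidants, and 22 is carried on at once to protect the α-centre.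

Step 14
Reactants: 22 (2R)-2-{(3R,6S)-6-[(1R)-1-hydroxy-2-(2,6,6-trimethyl-3-oxocyclohex-1-en-1-yl)ethyl]-6-methyl-1,2-dioxan-3-yl}propanal
Product: 23 (2R)-2-{(3R,6S)-6-[(1R)-1-hydroxy-2-(2,6,6-trimethyl-3-oxocyclohex-1-en-1-yl)ethyl]-6-methyl-1,2-dioxan-3-yl}propanoic acid
Conditions: NaClO2, NaH2PO4, 2-methylbut-2-ene, t-BuOH/H2O, 0 °C → rt
Reagents that add atoms: sodium chlorite, [Na+].[O-]Cl=O
Why: Pinnick oxidation at mildly acidic pH, which should not epimerise the α-centre or trigger β-elimination of the peroxide; the scavenger removes HOCl before it can touch the enone.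

Step 15
Reactants: 23 (2R)-2-{(3R,6S)-6-[(1R)-1-hydroxy-2-(2,6,6-trimethyl-3-oxocyclohex-1-en-1-yl)ethyl]-6-methyl-1,2-dioxan-3-yl}propanoic acid
Product: 24 methyl (2R)-2-{(3R,6S)-6-[(1R)-1-hydroxy-2-(2,6,6-trimethyl-3-oxocyclohex-1-en-1-yl)ethyl]-6-methyl-1,2-dioxan-3-yl}propanoate
Conditions: TMSCHN2, MeOH/toluene, 0 °C
Reagents that add atoms: trimethylsilyldiazomethane, C[Si](C)(C)C=[N+]=[N-]
Why: Base-free O-methylation of the carboxylic acid, so the β-peroxy ester never sees conditions that allow retro-oxa-Michael opening.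

Step 16
Reactants: 24 methyl (2R)-2-{(3R,6S)-6-[(1R)-1-hydroxy-2-(2,6,6-trimethyl-3-oxocyclohex-1-en-1-yl)ethyl]-6-methyl-1,2-dioxan-3-yl}propanoate
Product: 26 methyl (2R)-2-{(3R,6S)-6-methyl-6-[(E)-2-(2,6,6-trimethyl-3-oxocyclohex-1-en-1-yl)ethenyl]-1,2-dioxan-3-yl}propanoate, via sulfamate ester 25 (not isolated)
Conditions: Burgess reagent (MeO2CN–SO2NEt3), toluene, 50 °C
Reagents that add atoms: none
Why: Burgess dehydration by thermal syn-elimination of the sulfamate; the only β-hydrogens are on the CH2 next to the enone, so the alkene can form only toward the ring and into conjugation, and the neutral conditions should spare the peroxide.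

Step 17
Reactants: 26 methyl (2R)-2-{(3R,6S)-6-methyl-6-[(E)-2-(2,6,6-trimethyl-3-oxocyclohex-1-en-1-yl)ethenyl]-1,2-dioxan-3-yl}propanoate
Product: 27 diacarperoxide A, methyl (2R)-2-{(3R,6R)-6-methyl-6-[2-(2,6,6-trimethyl-3-oxocyclohex-1-en-1-yl)ethyl]-1,2-dioxan-3-yl}propanoate
Conditions: KO2CN=NCO2K, AcOH, CH2Cl2/MeOH, 0 °C → rt
Reagents that add atoms: none
Why: Diimide reduction by concerted syn-transfer of H2: it should reduce the accessible trans-disubstituted alkene, cannot reach the tetrasubstituted enone alkene, and does not cleave O–O bonds; no stereocentre is touched (the C6 descriptor changes from S to R only through the priority rules).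

**Compound list**

1 | 2,2-dimethylcyclopropane-1-carboxylic acid (racemic) | CC1(C)CC1C(=O)O | starting material
2 | 2,2-dimethylcyclopropane-1-carbonyl chloride (racemic) | CC1(C)CC1C(=O)Cl | intermediate
3 | pent-3-yn-1-ol | CC#CCCO | starting material
4 | pent-3-yn-1-yl pivalate | CC#CCCOC(=O)C(C)(C)C | intermediate
5 | chlorobis(cyclopentadienyl)[(2E)-5-(pivaloyloxy)pent-2-en-2-yl]zirconium (Cp rings drawn σ-bonded) | C/C(=C\CCOC(=O)C(C)(C)C)[Zr](Cl)(C1C=CC=C1)C1C=CC=C1 | intermediate (not isolated)
6 | dichloro[(2E)-5-(pivaloyloxy)pent-2-en-2-yl]aluminium | C/C(=C\CCOC(=O)C(C)(C)C)[Al](Cl)Cl | intermediate (not isolated)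
7 | (3E)-5-(2,2-dimethylcyclopropyl)-4-methyl-5-oxopent-3-en-1-yl pivalate (racemic) | C/C(=C\CCOC(=O)C(C)(C)C)C(=O)C1CC1(C)C | intermediate (not isolated)
8 | 2-(2,6,6-trimethyl-3-oxocyclohex-1-en-1-yl)ethyl pivalate | CC1=C(CCOC(=O)C(C)(C)C)C(C)(C)CCC1=O | intermediate
9 | 3-(2-hydroxyethyl)-2,4,4-trimethylcyclohex-2-en-1-one | CC1=C(CCO)C(C)(C)CCC1=O | intermediate
10 | (2,6,6-trimethyl-3-oxocyclohex-1-en-1-yl)acetaldehyde | CC1=C(CC=O)C(C)(C)CCC1=O | intermediate
11 | dichlorochromium alkoxide of 12 (racemic) | CC(=C)C(O[Cr](Cl)Cl)CC1=C(C)C(=O)CCC1(C)C | intermediate (not isolated)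
12 | 3-(2-hydroxy-3-methylbut-3-en-1-yl)-2,4,4-trimethylcyclohex-2-en-1-one (racemic) | CC(=C)C(O)CC1=C(C)C(=O)CCC1(C)C | intermediate
13 | 3-[2-(ethenyloxy)-3-methylbut-3-en-1-yl]-2,4,4-trimethylcyclohex-2-en-1-one (racemic) | CC(=C)C(OC=C)CC1=C(C)C(=O)CCC1(C)C | intermediate (not isolated)
14 | (4E)-4-methyl-6-(2,6,6-trimethyl-3-oxocyclohex-1-en-1-yl)hex-4-enal | O=CCC/C(C)=C/CC1=C(C)C(=O)CCC1(C)C | intermediate
15 | diisopinocampheylborinate of 16 (Ipc groups from (−)-α-pinene) | C=C[C@H](C)[C@@H](OB([C@H]1C[C@H]2C[C@@H]([C@@H]1C)C2(C)C)[C@H]1C[C@H]2C[C@@H]([C@@H]1C)C2(C)C)CC/C(C)=C/CC1=C(C)C(=O)CCC1(C)C | intermediate (not isolated)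
16 | 3-[(2E,6S,7S)-6-hydroxy-3,7-dimethylnona-2,8-dien-1-yl]-2,4,4-trimethylcyclohex-2-en-1-one | C=C[C@H](C)[C@@H](O)CC/C(C)=C/CC1=C(C)C(=O)CCC1(C)C | intermediate
17 | (3S,4S,7E)-3,7-dimethyl-9-(2,6,6-trimethyl-3-oxocyclohex-1-en-1-yl)nona-1,7-dien-4-yl methanesulfonate | C=C[C@H](C)[C@@H](OS(C)(=O)=O)CC/C(C)=C/CC1=C(C)C(=O)CCC1(C)C | intermediate
18 | (3S,4S)-3-methyl-6-{(2R,3R)-2-methyl-3-[(2,6,6-trimethyl-3-oxocyclohex-1-en-1-yl)methyl]oxiran-2-yl}hex-1-en-4-yl methanesulfonate | C=C[C@H](C)[C@@H](OS(C)(=O)=O)CC[C@@]1(C)O[C@@H]1CC2=C(C)C(=O)CCC2(C)C | intermediate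
19 | (3S,4S,7S,8R)-7-hydroperoxy-8-hydroxy-3,7-dimethyl-9-(2,6,6-trimethyl-3-oxocyclohex-1-en-1-yl)non-1-en-4-yl methanesulfonate | C=C[C@H](C)[C@@H](OS(C)(=O)=O)CC[C@](C)(OO)[C@H](O)CC1=C(C)C(=O)CCC1(C)C | intermediate
20 | 3-{(2R)-2-[(3S,6R)-6-[(2S)-but-3-en-2-yl]-3-methyl-1,2-dioxan-3-yl]-2-hydroxyethyl}-2,4,4-trimethylcyclohex-2-en-1-one | C=C[C@H](C)[C@H]1CC[C@@](C)([C@H](O)CC2=C(C)C(=O)CCC2(C)C)OO1 | intermediate
21 | 3-{(2R)-2-[(3S,6R)-6-[(2S)-3,4-dihydroxybutan-2-yl]-3-methyl-1,2-dioxan-3-yl]-2-hydroxyethyl}-2,4,4-trimethylcyclohex-2-en-1-one (both epimers at the new secondary carbinol) | OCC(O)[C@H](C)[C@H]1CC[C@@](C)([C@H](O)CC2=C(C)C(=O)CCC2(C)C)OO1 | intermediate (not isolated)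
22 | (2R)-2-{(3R,6S)-6-[(1R)-1-hydroxy-2-(2,6,6-trimethyl-3-oxocyclohex-1-en-1-yl)ethyl]-6-methyl-1,2-dioxan-3-yl}propanal | O=C[C@H](C)[C@H]1CC[C@@](C)([C@H](O)CC2=C(C)C(=O)CCC2(C)C)OO1 | intermediate
23 | (2R)-2-{(3R,6S)-6-[(1R)-1-hydroxy-2-(2,6,6-trimethyl-3-oxocyclohex-1-en-1-yl)ethyl]-6-methyl-1,2-dioxan-3-yl}propanoic acid | OC(=O)[C@H](C)[C@H]1CC[C@@](C)([C@H](O)CC2=C(C)C(=O)CCC2(C)C)OO1 | intermediate
24 | methyl (2R)-2-{(3R,6S)-6-[(1R)-1-hydroxy-2-(2,6,6-trimethyl-3-oxocyclohex-1-en-1-yl)ethyl]-6-methyl-1,2-dioxan-3-yl}propanoate | COC(=O)[C@H](C)[C@H]1CC[C@@](C)([C@H](O)CC2=C(C)C(=O)CCC2(C)C)OO1 | intermediate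
25 | N-(methoxycarbonyl)sulfamate ester of 24, triethylammonium salt | COC(=O)[C@H](C)[C@H]1CC[C@@](C)([C@H](OS(=O)(=O)[N-]C(=O)OC)CC2=C(C)C(=O)CCC2(C)C)OO1.CC[NH+](CC)CC | intermediate (not isolated)
26 | methyl (2R)-2-{(3R,6S)-6-methyl-6-[(E)-2-(2,6,6-trimethyl-3-oxocyclohex-1-en-1-yl)ethenyl]-1,2-dioxan-3-yl}propanoate | COC(=O)[C@H](C)[C@H]1CC[C@@](C)(/C=C/C2=C(C)C(=O)CCC2(C)C)OO1 | intermediate
27 | diacarperoxide A, methyl (2R)-2-{(3R,6R)-6-methyl-6-[2-(2,6,6-trimethyl-3-oxocyclohex-1-en-1-yl)ethyl]-1,2-dioxan-3-yl}propanoate | COC(=O)[C@H](C)[C@H]1CC[C@@](C)(CCC2=C(C)C(=O)CCC2(C)C)OO1 | target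

**Step count and risks**

Total step count: 17. Longest linear sequence: 16 steps (steps 2–17 from 3; step 1 is a one-step side branch to 2).

The three steps most likely to fail:

1. Step 3 (Proposed new method). What may go wrong: the tertiary cation set free from the cyclopropane may be drained by chloride capture, elimination to acyclic dienones or a five-ring closure faster than it attacks the deactivated enone carbon, or the hydrozirconation may deliver some of the regioisomeric alkenyl metal. Fallback by known chemistry, from 7 to 8: the sequence of step 3 is stopped after the acylation at −30 °C and 7 is isolated. HBr in AcOH opens the cyclopropane toward the gem-dimethyl carbon to give (3E)-8-bromo-4,8-dimethyl-5-oxonon-3-en-1-yl pivalate F1. Bu3SnH and AIBN (slow addition, benzene, 80 °C) generate the tertiary radical, which should close 6-endo onto the enone β-carbon in a polarity-matched conjugate addition to give 2-(2,6,6-trimethyl-3-oxocyclohexyl)ethyl pivalate F2. The more substituted enol ether, 2-{2,6,6-trimethyl-3-[(trimethylsilyl)oxy]cyclohex-2-en-1-yl}ethyl pivalate F3, is then made with TMSCl, NaI and Et3N, and Saegusa–Ito oxidation with Pd(OAc)2 in MeCN restores the C2=C3 bond and returns to 8.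

2. Step 12. What may go wrong: Grob-type fragmentation of the β-hydroxy hydroperoxide once base is present, E2 loss of the mesylate toward the allylic hydrogen at the neighbouring methine, or closure through the neighbouring hydroxyl to a tetrahydropyran. Fallback, from 18 to 20, with the order of the two C–O bond formations reversed so that the ring is closed under acid: 18 is treated with 2-methoxyprop-2-yl hydroperoxide and CsOH·H2O in DMF at 0 °C, which displaces the mesylate with inversion and gives (3S,4R)-4-[(2-methoxypropan-2-yl)peroxy]-3-methyl-6-{(2R,3R)-2-methyl-3-[(2,6,6-trimethyl-3-oxocyclohex-1-en-1-yl)methyl]oxiran-2-yl}hex-1-ene F4. Mild acid (pyridinium p-toluenesulfonate, wet MeOH) frees the hydroperoxide of the corresponding hydroperoxy epoxide F5, which under the same acid, or with added H3PMo12O40, should open the epoxide 6-exo at the tertiary carbon with inversion and give 20.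

3. Step 16. What may go wrong: ionisation of the activated, neopentyl-type carbinol next to the peroxide-bearing quaternary carbon, followed by a 1,2-shift or O–O cleavage instead of syn-elimination. Fallback, from 24 to 27, by radical deoxygenation instead of elimination and reduction: 24 is converted with 1,1'-thiocarbonyldiimidazole and DMAP in CH2Cl2 into the O-(imidazol-1-ylthiocarbonyl) derivative of 24, F6. Barton–McCombie reduction with Bu3SnH at high concentration (AIBN, toluene, 80 °C), so that hydrogen transfer outruns attack of the carbon radical on the O–O bond, should give 27 directly and make step 17 unnecessary.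

**Further compounds**

F1 | step 3 | (3E)-8-bromo-4,8-dimethyl-5-oxonon-3-en-1-yl pivalate | C/C(=C\CCOC(=O)C(C)(C)C)C(=O)CCC(C)(C)Br
F2 | step 3 | 2-(2,6,6-trimethyl-3-oxocyclohexyl)ethyl pivalate (diastereomer mixture) | CC1C(CCOC(=O)C(C)(C)C)C(C)(C)CCC1=O
F3 | step 3 | 2-{2,6,6-trimethyl-3-[(trimethylsilyl)oxy]cyclohex-2-en-1-yl}ethyl pivalate | CC1=C(O[Si](C)(C)C)CCC(C)(C)C1CCOC(=O)C(C)(C)C
F4 | step 12 | (3S,4R)-4-[(2-methoxypropan-2-yl)peroxy]-3-methyl-6-{(2R,3R)-2-methyl-3-[(2,6,6-trimethyl-3-oxocyclohex-1-en-1-yl)methyl]oxiran-2-yl}hex-1-ene | C=C[C@H](C)[C@H](OOC(C)(C)OC)CC[C@@]1(C)O[C@@H]1CC2=C(C)C(=O)CCC2(C)C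
F5 | step 12 | (3S,4R)-4-hydroperoxy-3-methyl-6-{(2R,3R)-2-methyl-3-[(2,6,6-trimethyl-3-oxocyclohex-1-en-1-yl)methyl]oxiran-2-yl}hex-1-ene | C=C[C@H](C)[C@H](OO)CC[C@@]1(C)O[C@@H]1CC2=C(C)C(=O)CCC2(C)C
F6 | step 16 | O-(imidazol-1-ylthiocarbonyl) derivative of 24 | COC(=O)[C@H](C)[C@H]1CC[C@@](C)([C@H](OC(=S)n2ccnc2)CC3=C(C)C(=O)CCC3(C)C)OO1
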